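## Retrosynthetic overview
1. Stereochemical reading of target 15: it is a head-to-tail 12-membered [3.3]metacyclophane dimer. Cyclohexene ring A is (3R,4S,5R), with 3,4-cis and 4,5-trans, which is the endo adduct of an E-chalcone. Ring B is (3R,4R,5R), with 3,4-trans and 4,5-cis, which is the C4 epimer of that same endo adduct.
2. 15 ⇒ 14 (six MOM ethers) ⇒ 12, the C2-symmetric endo,endo bis-adduct, by inverting one ketone α-carbon. The two ketones of 12 are equivalent, so either gives 14.
3. 12 ⇒ 2 × 9. A single dienyl-chalcone monomer undergoes a one-flask enantioselective double Diels–Alder cyclodimerisation that forms four C–C bonds and six stereocentres.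
4. 9 ⇒ 6 + 8 (Claisen–Schmidt). 6 ⇒ 3 + 5 (Suzuki). The starting materials are 1, 4 and 7.
5. Ring order: cyclohexene A forms first (intermolecular), then cyclohexene B and the macrocycle form in the same intramolecular event, and C4 of ring B is inverted last.

Locants for each cyclohexene: C1 (C–CH3, sp2), C2 (=CH), C3 (bears the macrocycle arene), C4 (bears the ketone), C5 (bears the 2,4-dioxygenated phenyl), C6 (CH2).

VANOL [3,3'-diphenyl-2,2'-binaphthalene-1,1'-diol] is used as whichever antipode gives the (3R,4S,5R) series. The sense is checked on the first batch of 12, and both antipodes of the ligand are equally available.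

## Route

Step 1
Reactants: 1 2,4-dihydroxyacetophenone
Product: 2 1-[2-hydroxy-4-(methoxymethoxy)phenyl]ethan-1-one
Conditions: MOMCl (1.1 equiv), K2CO3, acetone, 0 °C to rt
Reagents that add atoms: chloromethyl methyl ether (MOMCl), COCCl
Why: In this Williamson-type O-alkylation (MOM protection) the 2-OH is hydrogen-bonded to the acetyl group and is far less nucleophilic, so one equivalent of MOMCl reacts only at the 4-OH.

Step 2
Reactants: 2 1-[2-hydroxy-4-(methoxymethoxy)phenyl]ethan-1-one
Product: 3 1-[2-hydroxy-5-iodo-4-(methoxymethoxy)phenyl]ethan-1-one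
Conditions: NIS (1.05 equiv), MeCN, 0 °C to rt, dark
Reagents that add atoms: N-iodosuccinimide, O=C1CCC(=O)N1I
Why: In this electrophilic aromatic iodination C5 is para to the free phenol, ortho to OMOM and unhindered, whereas C3 is flanked by two oxygens, and neutral NIS leaves the MOM acetal intact.

Step 3
Reactants: 4 2-methylbut-1-en-3-yne
Product: 5 4,4,5,5-tetramethyl-2-[(1E)-3-methylbuta-1,3-dien-1-yl]-1,3,2-dioxaborolane
Conditions: HBpin (1.05 equiv), Cp2ZrHCl (5 mol %), Et3N (10 mol %), sealed tube, neat, 40 °C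
Reagents that add atoms: pinacolborane, CC1(C)OBOC1(C)C
Why: Zirconocene-hydride-catalysed syn hydroboration of the terminal alkyne places boron on the terminal carbon and gives only the E-alkenylboronate, because the 1,1-disubstituted alkene reacts much more slowly.

Step 4
Reactants: 3 1-[2-hydroxy-5-iodo-4-(methoxymethoxy)phenyl]ethan-1-one; 5 (E)-dienyl pinacol boronate
Product: 6 1-{2-hydroxy-4-(methoxymethoxy)-5-[(1E)-3-methylbuta-1,3-dien-1-yl]phenyl}ethan-1-one
Conditions: Pd(dppf)Cl2 (5 mol %), K2CO3 (3 equiv), dioxane/H2O, BHT (trace), 65 °C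
Reagents that add atoms: none
Why: Suzuki–Miyaura coupling retains the E-alkene geometry, the aryl iodide adds readily to zerovalent palladium, and the phenol, ketone and MOM groups tolerate aqueous carbonate.

Step 5
Reactants: 7 2,4-dihydroxybenzaldehyde
Product: 8 2,4-bis(methoxymethoxy)benzaldehyde
Conditions: MOMCl (3 equiv), K2CO3 (4 equiv), acetone, reflux
Reagents that add atoms: chloromethyl methyl ether (MOMCl), COCCl
Why: Williamson-type MOM protection with excess reagent and heat also alkylates the hydrogen-bonded 2-OH, which makes the aldehyde a usable aldol acceptor.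

Step 6
Reactants: 6 5-dienyl-2-hydroxy-4-MOM-acetophenone; 8 2,4-bis(methoxymethoxy)benzaldehyde
Product: 9 (E)-1-{2-hydroxy-4-(methoxymethoxy)-5-[(1E)-3-methylbuta-1,3-dien-1-yl]phenyl}-3-[2,4-bis(methoxymethoxy)phenyl]prop-2-en-1-one
Conditions: KOH (5 equiv), EtOH, rt, 36 h; then 1 M HCl to pH 6, 0 °C; store cold
Reagents that add atoms: none
Why: Claisen–Schmidt condensation (aldol, then E1cB dehydration) gives the thermodynamic E-enone, the MOM ethers and diene are inert to hydroxide, and the 2'-phenoxide keeps the chalcone from closing to the flavanone.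

Step 7
Reactants: 9 dienyl chalcone monomer (two molecules)
Product: 12 C2-symmetric endo,endo hexa-MOM macrocyclic bis-adduct [both cyclohexenes (3R,4S,5R)], via borate chelate 10 (not isolated), via endo mono-adduct 11 (not isolated)
Conditions: VANOL (1.1 equiv per 9, its enantiomer chosen for the (3R,4S,5R) series), B(OPh)3 (1.1 equiv per 9), 4 Å MS, PhCF3, 0.03 M, 0 to 40 °C; then H2O/MeOH work-up, chromatography (ligand recovered)
Reagents that add atoms: none
Why: This is an asymmetric Diels–Alder reaction of a boron-chelated 2'-hydroxychalcone run as an inter-/intramolecular cascade, in which chelation of the 2'-O and C=O to the VANOL borate locks the enone s-cis, lowers its LUMO and shields one face, so that the E-diene of a second monomer adds suprafacially and endo (C3/C4 cis from the endo mode, C4/C5 trans from the E-enone, ortho/para regiochemistry) to give 11, whose remaining diene and chelated enone sit on two stacked resorcinol decks and close ring B and the 12-membered ring by the same endo, same-face addition, setting all six stereocentres as (3R,4S,5R) twice.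

Step 8
Reactants: 12 C2-symmetric endo,endo hexa-MOM bis-adduct
Product: 14 hexa-MOM mono-C4-epimer [ring A (3R,4S,5R); ring B (3R,4R,5R)], via ketone mono-enolate 13 (not isolated)
Conditions: NaOMe (10 equiv), MeOH/THF 1:1, 60 °C, HPLC control; then AcOH, 0 °C; chromatography, recovered 12 and bis-epimer resubmitted
Reagents that add atoms: none
Why: This is a base-mediated α-epimerisation of a ketone through its enolate under thermodynamic control, in which only C4–H is acidic (C3 and C5 are untouched), the phenoxide–enolate is the same kind of species that operates in step 6, the two ketones of 12 are homotopic so the first inversion gives one compound with a statistical factor of two and turns one cis (axial/equatorial) bridge junction into a trans-diequatorial one, and the run is stopped at the maximum of 14.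

Step 9
Reactants: 14 hexa-MOM mono-C4-epimer
Product: 15 target CNP0244682.3
Conditions: 3 M aq HCl (cat. amount relative to solvent), MeOH, 40 °C, short time, argon
Reagents that add atoms: none
Why: Acid-catalysed acetal exchange (MOM methanolysis) frees the six phenols without touching a C–C bond or stereocentre, and the low temperature and short time stay below the threshold for acid enolisation at C4 and for phenol–ketone ketalisation.

## Compound list
1 | 2,4-dihydroxyacetophenone | CC(=O)c1ccc(O)cc1O | starting material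
2 | 1-[2-hydroxy-4-(methoxymethoxy)phenyl]ethan-1-one | CC(=O)c1ccc(OCOC)cc1O | intermediate
3 | 1-[2-hydroxy-5-iodo-4-(methoxymethoxy)phenyl]ethan-1-one | CC(=O)c1cc(I)c(OCOC)cc1O | intermediate
4 | 2-methylbut-1-en-3-yne | C=C(C)C#C | starting material
5 | 4,4,5,5-tetramethyl-2-[(1E)-3-methylbuta-1,3-dien-1-yl]-1,3,2-dioxaborolane | C=C(C)/C=C/B1OC(C)(C)C(C)(C)O1 | intermediate
6 | 1-{2-hydroxy-4-(methoxymethoxy)-5-[(1E)-3-methylbuta-1,3-dien-1-yl]phenyl}ethan-1-one | CC(=O)c1cc(/C=C/C(C)=C)c(OCOC)cc1O | intermediate
7 | 2,4-dihydroxybenzaldehyde | O=Cc1ccc(O)cc1O | starting material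
8 | 2,4-bis(methoxymethoxy)benzaldehyde | O=Cc1ccc(OCOC)cc1OCOC | intermediate
9 | (E)-chalcone monomer carrying a 5'-(E)-3-methylbutadienyl group, a free 2'-OH and 4',2,4-tris-OMOM | O=C(/C=C/c1ccc(OCOC)cc1OCOC)c1cc(/C=C/C(C)=C)c(OCOC)cc1O | intermediate
10 | spiro-borate chelate of 9 with VANOL (boron bound to both VANOL oxygens, the 2'-phenolate O and the carbonyl O; the axial chirality is not expressible in the SMILES) | C=C(C)/C=C/c1cc2c(cc1OCOC)O[B-]3(Oc4c(c(-c5ccccc5)cc5ccccc45)-c4c(O3)c3ccccc3cc4-c3ccccc3)[O+]=C2/C=C/c1ccc(OCOC)cc1OCOC | intermediate (not isolated)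
11 | endo mono-adduct, shown boron-free: a (3R,4S,5R)-1-methylcyclohexene in which C3 bears the arene that still carries the E-enone, C4 bears the aroyl group whose arene still carries the E-diene, and C5 bears 2,4-bis(OMOM)phenyl | CC1=C[C@@H](c2cc(C(=O)/C=C/c3ccc(OCOC)cc3OCOC)c(O)cc2OCOC)[C@@H](C(=O)c2cc(/C=C/C(C)=C)c(OCOC)cc2O)[C@H](c2ccc(OCOC)cc2OCOC)C1 | intermediate (not isolated)
12 | C2-symmetric endo,endo bis-adduct: a 12-membered [3.3]metacyclophane-dione with both cyclohexenes (3R,4S,5R) (3,4-cis, 4,5-trans), six MOM ethers and two free chelated OH | CC1=C[C@H]2c3cc(c(O)cc3OCOC)C(=O)[C@@H]3[C@@H](C=C(C)C[C@H]3c3ccc(OCOC)cc3OCOC)c3cc(c(O)cc3OCOC)C(=O)[C@H]2[C@H](c2ccc(OCOC)cc2OCOC)C1 | intermediate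
13 | mono-enolate of 12 at one ketone/C4, drawn as the neutral enol with C=C geometry unspecified | CC1=C[C@H]2c3cc(c(O)cc3OCOC)C(O)=C3[C@@H](C=C(C)C[C@H]3c3ccc(OCOC)cc3OCOC)c3cc(c(O)cc3OCOC)C(=O)[C@H]2[C@H](c2ccc(OCOC)cc2OCOC)C1 | intermediate (not isolated)
14 | hexa-MOM mono-C4-epimer: ring A (3R,4S,5R), ring B (3R,4R,5R) (3,4-trans, 4,5-cis) | CC1=C[C@H]2c3cc(c(O)cc3OCOC)C(=O)[C@H]3[C@@H](C=C(C)C[C@H]3c3ccc(OCOC)cc3OCOC)c3cc(c(O)cc3OCOC)C(=O)[C@H]2[C@H](c2ccc(OCOC)cc2OCOC)C1 | intermediate
15 | CNP0244682.3: octaphenol, ring A (3R,4S,5R), ring B (3R,4R,5R) | CC1=C[C@H]2c3cc(c(O)cc3O)C(=O)[C@H]3[C@@H](C=C(C)C[C@H]3c3ccc(O)cc3O)c3cc(c(O)cc3O)C(=O)[C@H]2[C@H](c2ccc(O)cc2O)C1 | target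

## Count and risks
Total steps: 9. Longest linear sequence: 7 (steps 1, 2, 4, 6, 7, 8, 9).

**Step 7 (most likely to fail).** Exo adducts, mixed endo/exo macrocycles or oligomers may outweigh the endo,endo dimer.
- The fallback replaces the homodimerisation with a stepwise cross-cycloaddition. It sets out from 3, 6 and 8 and returns at 11.
- Condensing 3 with 8 (KOH, EtOH) gives the dienophile-only iodochalcone F1.
- F1 reacts with the diene-only ketone 6 under the same VANOL borate. No oligomer can form, and the endo cross-adduct F2 is separated from its exo isomer at this small-molecule stage.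
- Suzuki coupling of F2 with 5 gives the dienyl cross-adduct F3.
- Claisen–Schmidt condensation of the acetyl group of F3 with 8 at rt delivers 11 as an isolated compound.
- 11 is then closed on its own at 0.002 M with the borate to give 12.

**Step 8.** The equilibrium inside the macrocycle may lie far on the side of 12, or enolisation may be blocked by ring strain.
- The fallback moves the inversion ahead of macrocyclisation. It sets out from 11 and returns at 14.
- 11 is obtained by stopping step 7 at 0 °C and partial conversion.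
- Its single ketone α-stereocentre is equilibrated in the unstrained open form (NaOMe, MeOH/THF) to the C4-epimeric mono-adduct F4, which is separated while 11 is recycled.
- The borate-promoted intramolecular endo Diels–Alder reaction of F4 then builds ring A last and arrives directly at 14.

**Step 9.** Free phenols in acid may ketalise the ring A ketone, add to the trisubstituted alkenes, or let C4 re-equilibrate.
- The fallback never lets phenol and acid coexist. It sets out from 14 and returns at 15.
- TMSOTf with 2,2'-bipyridyl in MeCN at 0 °C exchanges the aryl MOM ethers for silyl ethers and silylates the two free phenols, giving the octakis(trimethylsilyl) ether F5.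
- F5 is hydrolysed with neutral aqueous MeOH to 15.

## Further compounds
F1 | step 7 | (E)-1-[2-hydroxy-5-iodo-4-(methoxymethoxy)phenyl]-3-[2,4-bis(methoxymethoxy)phenyl]prop-2-en-1-one | O=C(/C=C/c1ccc(OCOC)cc1OCOC)c1cc(I)c(OCOC)cc1O
F2 | step 7 | endo cross-adduct, a (3R,4S,5R)-cyclohexene with C3 5-acetyl-4-hydroxy-2-(OMOM)phenyl, C4 2-hydroxy-5-iodo-4-(OMOM)benzoyl and C5 2,4-bis(OMOM)phenyl | CC1=C[C@@H](c2cc(C(C)=O)c(O)cc2OCOC)[C@@H](C(=O)c2cc(I)c(OCOC)cc2O)[C@H](c2ccc(OCOC)cc2OCOC)C1
F3 | step 7 | dienyl cross-adduct (iodide of F2 replaced by (E)-3-methylbuta-1,3-dienyl) | CC1=C[C@@H](c2cc(C(C)=O)c(O)cc2OCOC)[C@@H](C(=O)c2cc(/C=C/C(C)=C)c(OCOC)cc2O)[C@H](c2ccc(OCOC)cc2OCOC)C1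
F4 | step 8 | C4-epimeric mono-adduct, a (3R,4R,5R)-cyclohexene | CC1=C[C@@H](c2cc(C(=O)/C=C/c3ccc(OCOC)cc3OCOC)c(O)cc2OCOC)[C@H](C(=O)c2cc(/C=C/C(C)=C)c(OCOC)cc2O)[C@H](c2ccc(OCOC)cc2OCOC)C1
F5 | step 9 | octakis(trimethylsilyl) ether of 15 | CC1=C[C@H]2c3cc(c(O[Si](C)(C)C)cc3O[Si](C)(C)C)C(=O)[C@H]3[C@@H](C=C(C)C[C@H]3c3ccc(O[Si](C)(C)C)cc3O[Si](C)(C)C)c3cc(c(O[Si](C)(C)C)cc3O[Si](C)(C)C)C(=O)[C@H]2[C@H](c2ccc(O[Si](C)(C)C)cc2O[Si](C)(C)C)C1
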